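Take time first, then each other given number in turn, and ask how far the answers move if it is off.

| flask | substrate | remark | time |
|---|---|---|---|
| blue | 0.40 M | the very flask that is asked about, followed so far |  |
| violet | 0.60 M | run made earlier |  |
| flask | 0.40 M |  | 6.0 d |

| blue: time / h | blue: target / % | violet: time / h | violet: target / % |
|---|---|---|---|
| 25.0 | 34 | 1.50 | 15 |
| 50.0 | 29 | 3.00 | 26 |
| 72.0 | 30 | 6.00 | 30 |
| 96.0 | 32 | 12.0 | 26 |
| 120 | 31 | 20.0 | 29 |

(scatter of a reading: 2 percentage points)

- ash: at 6.0 d take out 90 % of the target then present, then wait 40 h
- cedar: at 6.0 d add substrate, 50.0 % of the amount charged, then wait 40 h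
- oak: change nothing and wait 40 h more

- what is taken out of target is counted as made
- on the list of suspects stand: substrate <-> target; target <-> isomer of the product; isomer of the product <-> substrate; substrate <-> dormant form
- additions bring no volume worth counting

1. target, in percent of the substrate first charged, at 6.0 d
2. which option adds most target ("none" when 2 percentage points or less is all one gets) (ash / cedar / oak / none)
3. target present, with what was taken out counted in, in percent of the substrate first charged, after ash
4. target present, with what was taken out counted in, in percent of the substrate first charged, after cedar

You can afford to know the wait badly: the violet run stands at half of its later level after 1.50 h, and the wait of 40 h is far longer, so I count it as complete. The concentration matters as little, since the readings at 6.00 h in violet and 72.0 h in blue both give 30 % at 0.60 M and 0.40 M.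

What you must know well is s, the share of whatever stands in the flask that is target at rest. Each suspected step runs both ways, so I commit, as my own reading and unproven, to thermodynamic control: the flask returns to s of its remaining total. With f the share taken out and a the share added:

after ash = f·s + s·(1 − f·s)

after cedar = s·(1 + a)

An error of 2 percentage points in s moves ash by 2.7 points and cedar by 3 points. The mean of the blue readings gives s = 31.2 %, uncertain by 0.89 points. So I expect 50.5 % after ash and 46.8 % after cedar, and I pick ash.

The forecast gives 31 % now, 41 % after ash and 46 % after cedar, and picks cedar: “Ash is unproven, so cedar is the robust pick”.

The blue flask gives 31.4 %, 50.7 % after ash and 47.1 % after cedar, so ash wins, adding 19 points against 16 points for cedar and 0 points for oak.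

    substrate ⇌ target (K = 1.30, k = 0.0480 h⁻¹)
    target ⇌ isomer of the product (K = 0.970, k = 1.60 h⁻¹)
    isomer of the product ⇌ substrate (k = 0.200 h⁻¹)
    substrate ⇌ dormant form (K = 0.580, k = 0.0560 h⁻¹)

The forecast and the blue flask part on ash, 41 % against 50.7 %. Of that total, 28.3 % was taken out and 22.5 % stands in the flask after the wait, which is what s gives for the remainder, 22.4 %. The neighbouring flask is left untouched until 10 d; with nothing taken or added, the same reckoning gives s of the charge, 31.2 %, and that flask holds 31.4 % target.

The data were computed with made-up constants; noise was put on by code.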